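A charge of 0.50 mM of starting material, given in 3 portions, meets partner that the held gas tops up towards 0.13 mM, and I want the share of that charge that reaches product.

    starting material ⇌ intermediate A (K1 = 1.8, k1 = 0.040 s⁻¹)
    intermediate A ⇌ intermediate B (K2 = 1.3, k2 = 0.0078 s⁻¹)
    intermediate A → decomposed reagent (k3 = 0.038 s⁻¹)
    gas ⇌ partner, rate k4*(csat - [partner]) (k4 = 4.4 s⁻¹, csat = 0.13 mM)
    partner + intermediate D → product (k5 = 140 M⁻¹ s⁻¹)
    starting material + partner ⇌ intermediate C (K6 = 5700 M⁻¹, k6 = 160 M⁻¹ s⁻¹)
    partner + intermediate B ⇌ intermediate D (K7 = 59000 M⁻¹, k7 = 400 M⁻¹ s⁻¹)

starting material 0.50 mM (in portions, 3); gas 0.13 mM (held); time 2.0 h; the portions of starting material follow each other after 1.2 s, the first at the start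

- the state of affairs at 2.0 h: stopped, and by what, or still going (forward and back rates have come level / all of the starting material has reacted / it is still moving)
- the product standing at 2.0 h, as a percentage of the starting material charged

- at the start none of partner is dissolved
- the reaction counts as stopped when no species that holds the starting material changes by six tenths of a point or more over the second half of the time
- run time (flask): 2.0 h

In this flask the gas can deliver 0.572 mM s⁻¹ into an empty solution, far more than the 0.0260 mM s⁻¹ that step 7 would draw from saturated solution if the whole charge stood at once as intermediate B, and the constants of steps 5 and 6 are smaller, so I freeze partner at 0.13 mM and each step becomes pseudo-first-order. Starting material and intermediate C have no irreversible exit of their own in the scheme, so they delay material without dividing it, and the division happens at a chain of forks. Intermediate A crosses to intermediate B at 0.0078 s⁻¹ or decomposes at 0.038 s⁻¹; intermediate B goes on to intermediate D at 0.0520 s⁻¹ or back at 0.006000 s⁻¹; intermediate D goes to product at 0.0182 s⁻¹ or back at 0.006780 s⁻¹. The slowest of these constants, the return from intermediate B, stands for 2.78 min, far short of 2.0 h, so I expect the chain to run its course within minutes.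

Two extreme versions can be solved in the head. If nothing ever came back from intermediate B, the first fork would give 17.0%. If each return counted as lost, taking each fork once with forward chances of 17.0%, 89.7% and 72.9% would give 11.1%. The real flask lies between them, since a return is neither safe nor lost but a further try at the same odds. Summing those tries, intermediate B reaches product before falling back with chance 86.3%, and this gives the product share, the chance that intermediate A ends as product rather than decomposed reagent, of 15.1%.

The forecast says all of the starting material has reacted and 15%, on the ground that “only the irreversible exits to decomposed reagent and product matter”.

The simulation gives all of the starting material has reacted, with 0% of the charge left as starting material, and product at 15.1%, beside my 15.1%. The loss of intermediate A to decomposed reagent holds the product down. Strike that step and the fork at intermediate A has no second exit, so the product share rises to one. The simulated run without that loss gives 100% of product against 15.1%, which accounts for 100% of what is missing.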